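**Strategy.** Everything rests on removing C3–OH from ring A (the aryl on the Z-acrylate) and from ring C (the lactate aryl), so that both outer catechols become 4-substituted phenols. One tyrosinase/O2/ascorbate operation should put both oxygens back at the free C–H ortho to each C4–OH. Central ring B should be refused because its C4–OH is flanked by the C3 enol-ether oxygen and sits para to the propenoate. The precursor is therefore the bis-deoxy triphenol, already carrying the (R)-lactate centre, the E-cinnamate and the Z-enol ether. It is built from benzyl-masked monophenol blocks by Doebner condensation, Rh2(OAc)4-catalysed O–H insertion, Horner–Wadsworth–Emmons olefination and one global debenzylation.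

Key step: step 10

Remark on the chemistry: the carbon that receives phosphorus and the aryloxy group in step 7 forms as both epimers. It becomes sp2 in step 8, so it is drawn without a descriptor.

Design notes:
- Ring C stays masked until the O–H insertion is over, so that ring B C3–OH is the only O–H bond the carbenoid meets.
- Benzyl is chosen because all three blocks are sold, or made in one step, in that form.
- The two alkenes bar hydrogenolysis, so the ethers are cleaved with BCl3 and a cation scavenger.
- Ring B is left unmasked in the key step, so nothing has to be removed once the catechols exist.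

Step 1
Reactants: 1 O-benzyl-D-tyrosine
Product: 4 (R)-3-[4-(benzyloxy)phenyl]-2-hydroxypropanoic acid, via diazonium carboxylate 2 (not isolated), via alpha-lactone 3 (not isolated)
Conditions: NaNO2, 1 M aq. H2SO4/1,4-dioxane, 0 °C → rt
Reagents that add atoms: water, O
Why: Diazotisation of an α-amino acid, in which the neighbouring carboxylate expels N2 with inversion to give the alpha-lactone and water opens it at carbon with a second inversion, so the (R) configuration of 1 is retained in 4 while the benzyl ether keeps nitrous acid off the aromatic ring.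

Step 2
Reactants: 4 (R)-3-[4-(benzyloxy)phenyl]-2-hydroxypropanoic acid
Product: 5 methyl (R)-3-[4-(benzyloxy)phenyl]-2-hydroxypropanoate
Conditions: MeOH, H2SO4 (cat.), reflux
Reagents that add atoms: methanol, CO
Why: Fischer esterification, which does not touch the C–O bond at the stereocentre and leaves the aryl benzyl ether intact.

Step 3
Reactants: 5 methyl (R)-3-[4-(benzyloxy)phenyl]-2-hydroxypropanoate; 6 Meldrum's acid
Product: 7 malonic half ester of 5, 3-{[(R)-3-(4-benzyloxyphenyl)-1-methoxy-1-oxopropan-2-yl]oxy}-3-oxopropanoic acid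
Conditions: toluene, 110 °C
Reagents that add atoms: none
Why: Ring-opening acylation of an alcohol by Meldrum's acid with loss of acetone is the standard route to malonic half esters, the single hydroxyl of 5 is the only nucleophile present, and acylation on oxygen cannot disturb the stereocentre.

Step 4
Reactants: 8 3,4-dihydroxybenzaldehyde (protocatechualdehyde)
Product: 9 4-(benzyloxy)-3-hydroxybenzaldehyde
Conditions: BnBr (1.0 equiv), NaHCO3, DMF, 40 °C
Reagents that add atoms: benzyl bromide, BrCc1ccccc1
Why: Regioselective Williamson etherification, because the C4–OH para to the formyl group is much the more acidic, so the weak base ionises only this hydroxyl and one equivalent of benzyl bromide alkylates it.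

Step 5
Reactants: 7 malonic half ester; 9 4-(benzyloxy)-3-hydroxybenzaldehyde
Product: 10 methyl (R)-3-[4-(benzyloxy)phenyl]-2-{[(E)-3-(4-benzyloxy-3-hydroxyphenyl)prop-2-enoyl]oxy}propanoate
Conditions: pyridine, piperidine (cat.), 55 °C
Reagents that add atoms: none
Why: Knoevenagel–Doebner condensation of a malonic half ester, in which amine-catalysed addition to the aldehyde and decarboxylative elimination give the E-cinnamate, the free ring B C3–OH is tolerated, and the amine bases are too weak to epimerise the α-acyloxy ester centre.

Step 6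
Reactants: 11 trimethyl phosphonoacetate
Product: 12 methyl 2-diazo-2-(dimethoxyphosphoryl)acetate
Conditions: p-ABSA, DBU, MeCN, 0 °C → rt
Reagents that add atoms: 4-acetamidobenzenesulfonyl azide (p-ABSA), CC(=O)Nc1ccc(cc1)S(=O)(=O)N=[N+]=[N-]
Why: Regitz diazo transfer from a sulfonyl azide to a doubly activated methylene group, a standard preparation of diazophosphonoacetates.

Step 7
Reactants: 10 cinnamate phenol; 12 methyl 2-diazo-2-(dimethoxyphosphoryl)acetate
Product: 13 methyl (R)-3-[4-(benzyloxy)phenyl]-2-{[(E)-3-{4-benzyloxy-3-[1-(dimethoxyphosphoryl)-2-methoxy-2-oxoethoxy]phenyl}prop-2-enoyl]oxy}propanoate (both epimers at the phosphorus-bearing carbon)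
Conditions: Rh2(OAc)4 (2 mol %), 4 Å MS, toluene, 80 °C, slow addition of 12
Reagents that add atoms: none
Why: Rhodium-carbenoid O–H insertion of a diazophosphonoacetate into a phenol is a known route to 2-aryloxyphosphonoacetates, ring B C3–OH is the only O–H bond in 10, the electron-poor cinnamate alkene and the arenes do not compete (such insertions are run in aromatic solvents), and the new centre is erased in step 8.

Step 8
Reactants: 13 aryloxyphosphonoacetate; 14 4-(benzyloxy)benzaldehyde
Product: 15 tris(benzyl) ether of the precursor, methyl (Z)-3-[4-(benzyloxy)phenyl]-2-{2-benzyloxy-5-[(E)-3-{[(R)-3-(4-benzyloxyphenyl)-1-methoxy-1-oxopropan-2-yl]oxy}-3-oxoprop-1-enyl]phenoxy}prop-2-enoate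
Conditions: LiCl, DBU, MeCN/THF, 0 °C → rt
Reagents that add atoms: none
Why: Horner–Wadsworth–Emmons olefination under Masamune–Roush conditions, where lithium chelation lets DBU ionise only the phosphonoacetate C–H and not the lactate C–H, addition of the stabilised anion to the aromatic aldehyde is reversible, and the geometry should follow product stability, which puts ring A trans to CO2Me and cis to the aryloxy group (Z), any E isomer being removed by chromatography.

Step 9
Reactants: 15 tris(benzyl) ether
Product: 16 bis-deoxy precursor, methyl (Z)-2-{2-hydroxy-5-[(E)-3-{[(R)-3-(4-hydroxyphenyl)-1-methoxy-1-oxopropan-2-yl]oxy}-3-oxoprop-1-enyl]phenoxy}-3-(4-hydroxyphenyl)prop-2-enoate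
Conditions: BCl3, C6HMe5, CH2Cl2, −78 °C; then CHCl3/MeOH
Reagents that add atoms: none
Why: Lewis-acid debenzylation of aryl benzyl ethers with a non-basic cation scavenger, in which BCl3 ionises only the benzylic C–O bonds at −78 °C and pentamethylbenzene captures the benzyl cations by Friedel–Crafts alkylation, so both alkenes, the three esters, the sp2 C–O bonds of the enol ether and the stereocentre are left alone.

Step 10
Reactants: 16 bis-deoxy precursor
Product: 18 target CNP0178751.1, via ring-C monocatechol 17 (not isolated)
Conditions: tyrosinase (Agaricus bisporus), O2 (1 atm), sodium L-ascorbate (excess, in portions), KH2PO4/K2HPO4 buffer pH 6.8/DMSO 9:1, 25 °C; then 1 M HCl to pH 3, EtOAc, reversed-phase chromatography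
Reagents that add atoms: dioxygen, O=O
Why: Proposed new method: the oxy form of the enzyme, a peroxide bridging two divalent copper ions, binds a phenolate at copper and transfers one peroxide oxygen to the ortho carbon by electrophilic aromatic substitution, while ascorbate returns any material leaving at the quinone level to the catechol and keeps the enzyme out of its resting form. The closest known reaction type is the tyrosinase/ascorbate conversion of simple 4-substituted phenols (tyrosol, tyrosine esters, 4-coumarates) and of exposed tyrosine residues of peptides into catechols, whereas two such oxygenations on one triphenolic ester of this size with a third phenol left alone have not been shown. No ring is closed and no stereocentre is formed, and the lactate centre, the esters and both alkene geometries should be untouched at pH 6.8 and 25 °C. The selectivity needed is between rings: A and C each offer a 4-substituted phenol whose two ortho C–H positions are equivalent, so each can give only one regioisomer, and their long para substituents can point out of the active-site funnel. Ring B carries the bulky enol-ether oxygen on C3 next to its C4–OH, which hinders binding and reorientation of the phenolate at copper, and its para propenoate lowers the nucleophilicity of C5, so it should behave as a non-substrate. Ring C, the more electron-rich alkylphenol, is expected to react first (17) and the ester-conjugated ring A second.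

**Compound list**

1 | O-benzyl-D-tyrosine, (R)-2-amino-3-[4-(benzyloxy)phenyl]propanoic acid | N[C@H](Cc1ccc(OCc2ccccc2)cc1)C(=O)O | starting material
2 | diazonium carboxylate, (R)-2-[4-(benzyloxy)phenyl]-1-carboxylatoethanediazonium | N#[N+][C@H](Cc1ccc(OCc2ccccc2)cc1)C(=O)[O-] | intermediate
3 | alpha-lactone, (S)-3-[4-(benzyloxy)benzyl]oxiran-2-one | O=C1O[C@H]1Cc1ccc(OCc2ccccc2)cc1 | intermediate
4 | (R)-3-[4-(benzyloxy)phenyl]-2-hydroxypropanoic acid | O[C@H](Cc1ccc(OCc2ccccc2)cc1)C(=O)O | intermediate
5 | methyl (R)-3-[4-(benzyloxy)phenyl]-2-hydroxypropanoate | O[C@H](Cc1ccc(OCc2ccccc2)cc1)C(=O)OC | intermediate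
6 | Meldrum's acid, 2,2-dimethyl-1,3-dioxane-4,6-dione | CC1(C)OC(=O)CC(=O)O1 | starting material
7 | malonic half ester of 5 | OC(=O)CC(=O)O[C@H](Cc1ccc(OCc2ccccc2)cc1)C(=O)OC | intermediate
8 | 3,4-dihydroxybenzaldehyde | O=Cc1ccc(O)c(O)c1 | starting material
9 | 4-(benzyloxy)-3-hydroxybenzaldehyde | O=Cc1ccc(OCc2ccccc2)c(O)c1 | intermediate
10 | (R)-lactate (E)-cinnamate with free ring B C3–OH, rings B and C O-benzylated | Oc1cc(/C=C/C(=O)O[C@H](Cc2ccc(OCc3ccccc3)cc2)C(=O)OC)ccc1OCc1ccccc1 | intermediate
11 | trimethyl phosphonoacetate | COC(=O)CP(=O)(OC)OC | starting material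
12 | methyl 2-diazo-2-(dimethoxyphosphoryl)acetate | COC(=O)C(=[N+]=[N-])P(=O)(OC)OC | intermediate
13 | ring B 3-O-[1-(dimethoxyphosphoryl)-2-methoxy-2-oxoethyl] ether of 10, both epimers at the phosphorus-bearing carbon | COC(=O)C(Oc1cc(/C=C/C(=O)O[C@H](Cc2ccc(OCc3ccccc3)cc2)C(=O)OC)ccc1OCc1ccccc1)P(=O)(OC)OC | intermediate
14 | 4-(benzyloxy)benzaldehyde | O=Cc1ccc(OCc2ccccc2)cc1 | starting material
15 | tris(benzyl) ether of 16, (Z)-enol ether, (E)-cinnamate, (R) | COC(=O)/C(=C/c1ccc(OCc2ccccc2)cc1)Oc1cc(/C=C/C(=O)O[C@H](Cc2ccc(OCc3ccccc3)cc2)C(=O)OC)ccc1OCc1ccccc1 | intermediate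
16 | bis-deoxy precursor (rings A and C 4-hydroxyphenyl) | COC(=O)/C(=C/c1ccc(O)cc1)Oc1cc(/C=C/C(=O)O[C@H](Cc2ccc(O)cc2)C(=O)OC)ccc1O | intermediate
17 | ring-C monocatechol (ring C 3,4-dihydroxyphenyl, ring A 4-hydroxyphenyl) | COC(=O)/C(=C/c1ccc(O)cc1)Oc1cc(/C=C/C(=O)O[C@H](Cc2ccc(O)c(O)c2)C(=O)OC)ccc1O | intermediate
18 | CNP0178751.1, methyl (Z)-3-(3,4-dihydroxyphenyl)-2-{2-hydroxy-5-[(E)-3-{[(R)-3-(3,4-dihydroxyphenyl)-1-methoxy-1-oxopropan-2-yl]oxy}-3-oxoprop-1-enyl]phenoxy}prop-2-enoate | COC(=O)/C(=C/c1ccc(O)c(O)c1)Oc1cc(/C=C/C(=O)O[C@H](Cc2ccc(O)c(O)c2)C(=O)OC)ccc1O | target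

**Step count.** Total: 10 steps. Longest linear sequence: 8 steps (1, 2, 3, 5, 7, 8, 9, 10) from 1.

**Steps most likely to fail**

**Step 10 (bears the label "Proposed new method:").**
- What may go wrong:
  - no turnover, because the substrate is too large or too poorly soluble for the active site;
  - stalling after the first oxygenation, because the ring A phenol is deactivated by conjugation with its ester;
  - oxidation outrunning the ascorbate, so that quinone-level material couples or polymerises;
  - slow co-oxidation of ring B;
  - ester hydrolysis by impurities in the enzyme preparation.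
- Fallback (known chemistry only): both catechols are brought in ready-made and benzyl-masked, and the same assembly is repeated. It sets out from 9 (with 6 and 12) and comes back at 18.
- Ring C block: purchased sodium (R)-3-(3,4-dihydroxyphenyl)lactate F1 is esterified (HCl, MeOH) to methyl (R)-3-(3,4-dihydroxyphenyl)-2-hydroxypropanoate F2. Both phenols are benzylated (BnBr, K2CO3, acetone, under N2) to the bis(benzyl) ether F3, and 6 in hot toluene gives the malonic half ester F4.
- Assembly: Doebner condensation of F4 with 9 gives the cinnamate phenol F5, and Rh2(OAc)4-catalysed insertion of 12 gives the phosphonate F6. LiCl/DBU olefination with purchased 3,4-bis(benzyloxy)benzaldehyde F7 gives the pentabenzyl ether F8, and BCl3/C6HMe5 at −78 °C releases 18.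

**Step 8.**
- What may go wrong: poor Z/E selectivity of the olefination, sluggish addition to the electron-rich aldehyde, or base-induced epimerisation next to the lactate ester.
- Fallback: the geometry is set by a Heck arylation instead of by the olefination. It sets out from 13 and comes back at 15.
- 13 is olefinated with paraformaldehyde (LiCl, DBU, MeCN), where no geometry arises, to the 2-aryloxyacrylate F9.
- Jeffery-type Heck arylation with purchased 1-(benzyloxy)-4-iodobenzene F10 (Pd(OAc)2, Bu4NCl, NaHCO3, DMF, 70 °C) should take the terminal =CH2 in preference to the 1,2-disubstituted cinnamate.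
- Syn insertion and syn β-hydride elimination from the less crowded rotamer place the new aryl group trans to CO2Me. This is the outcome of the familiar Z-selective arylation of 2-acetamidoacrylates and other α-heteroatom-substituted acrylates.

**Step 7.**
- What may go wrong: diversion of the carbenoid (ylide formation at ether oxygens, attack on the electron-rich arenes, insertion into traces of water), or low reactivity of the hindered, hydrogen-bonded phenol.
- Fallback: the O–C bond is made by SN2 displacement and the alkene by E1cB elimination, which bypasses steps 7 and 8. It sets out from 10 and comes back at 15.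
- Electrophile: purchased 4'-(benzyloxy)acetophenone F11 is carbomethoxylated (NaH, dimethyl carbonate) to the β-keto ester F12 and chlorinated (SO2Cl2, CH2Cl2, 0 °C) to the 2-chloro β-keto ester F13.
- Coupling: K2CO3 in acetone joins 10 and F13 to the 2-aryloxy β-keto ester F14, the classical aryloxylation of α-halo β-keto esters.
- Alkene: NaBH4 at −10 °C reduces only the ketone to the β-hydroxy ester F15. Acetylation (Ac2O, pyridine) gives the β-acetoxy ester F16, and DBU-induced loss of acetic acid should give the conjugated enol ether under thermodynamic control as the Z isomer 15.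

**Further compounds**

F1 | step 10 | sodium (R)-3-(3,4-dihydroxyphenyl)lactate (purchased) | O[C@H](Cc1ccc(O)c(O)c1)C(=O)[O-].[Na+]
F2 | step 10 | methyl (R)-3-(3,4-dihydroxyphenyl)-2-hydroxypropanoate | O[C@H](Cc1ccc(O)c(O)c1)C(=O)OC
F3 | step 10 | methyl (R)-3-[3,4-bis(benzyloxy)phenyl]-2-hydroxypropanoate | O[C@H](Cc1ccc(OCc2ccccc2)c(OCc2ccccc2)c1)C(=O)OC
F4 | step 10 | malonic half ester of F3 | OC(=O)CC(=O)O[C@H](Cc1ccc(OCc2ccccc2)c(OCc2ccccc2)c1)C(=O)OC
F5 | step 10 | (E)-cinnamate of F3 with free ring B C3–OH and 4-O-benzyl | Oc1cc(/C=C/C(=O)O[C@H](Cc2ccc(OCc3ccccc3)c(OCc3ccccc3)c2)C(=O)OC)ccc1OCc1ccccc1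
F6 | step 10 | 2-aryloxyphosphonoacetate from F5, both epimers at the phosphorus-bearing carbon | COC(=O)C(Oc1cc(/C=C/C(=O)O[C@H](Cc2ccc(OCc3ccccc3)c(OCc3ccccc3)c2)C(=O)OC)ccc1OCc1ccccc1)P(=O)(OC)OC
F7 | step 10 | 3,4-bis(benzyloxy)benzaldehyde (purchased) | O=Cc1ccc(OCc2ccccc2)c(OCc2ccccc2)c1
F8 | step 10 | pentabenzyl ether of 18 | COC(=O)/C(=C/c1ccc(OCc2ccccc2)c(OCc2ccccc2)c1)Oc1cc(/C=C/C(=O)O[C@H](Cc2ccc(OCc3ccccc3)c(OCc3ccccc3)c2)C(=O)OC)ccc1OCc1ccccc1
F9 | step 8 | 2-aryloxyacrylate from 13 and formaldehyde | COC(=O)C(=C)Oc1cc(/C=C/C(=O)O[C@H](Cc2ccc(OCc3ccccc3)cc2)C(=O)OC)ccc1OCc1ccccc1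
F10 | step 8 | 1-(benzyloxy)-4-iodobenzene (purchased) | Ic1ccc(OCc2ccccc2)cc1
F11 | step 7 | 4'-(benzyloxy)acetophenone (purchased) | CC(=O)c1ccc(OCc2ccccc2)cc1
F12 | step 7 | methyl 3-[4-(benzyloxy)phenyl]-3-oxopropanoate | COC(=O)CC(=O)c1ccc(OCc2ccccc2)cc1
F13 | step 7 | methyl 3-[4-(benzyloxy)phenyl]-2-chloro-3-oxopropanoate | COC(=O)C(Cl)C(=O)c1ccc(OCc2ccccc2)cc1
F14 | step 7 | 2-aryloxy β-keto ester from 10 and F13, epimers at C2 | COC(=O)C(Oc1cc(/C=C/C(=O)O[C@H](Cc2ccc(OCc3ccccc3)cc2)C(=O)OC)ccc1OCc1ccccc1)C(=O)c1ccc(OCc2ccccc2)cc1
F15 | step 7 | 2-aryloxy β-hydroxy ester, diastereomer mixture | COC(=O)C(Oc1cc(/C=C/C(=O)O[C@H](Cc2ccc(OCc3ccccc3)cc2)C(=O)OC)ccc1OCc1ccccc1)C(O)c1ccc(OCc2ccccc2)cc1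
F16 | step 7 | 2-aryloxy β-acetoxy ester, diastereomer mixture | COC(=O)C(Oc1cc(/C=C/C(=O)O[C@H](Cc2ccc(OCc3ccccc3)cc2)C(=O)OC)ccc1OCc1ccccc1)C(OC(C)=O)c1ccc(OCc2ccccc2)cc1
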